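**Retrosynthetic overview**
- The target is the [5+2] adduct (bicyclo[3.2.1]octenedione) of trans-ozic acid, through its C14=C15 vinyl group, and a ring-B-contracted abietane 2-methoxy-1,4-quinone carrying a C(OH)CHO centre; this cycloaddition is the last step.
- Key disconnection in the quinone half: the tertiary C9–O bond, made in one oxidation (arene → quinone → quinone methide → conjugate hydration → quinone) that also sets the carbinol centre.
- The ring-contracted aldehyde comes from a trans-abietane (DDQ dehydrogenation, iodine(III) 6→5 ring contraction); the abietane comes from an enantioselective proton-initiated bicyclisation of a homogeranyl arene.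
- trans-Ozic acid comes from (−)-abietic acid: 13,14-cleavage, enal → 8(17)-methylene transposition, C12–C13 cleavage, then two Wittig reactions; its four stereocentres are bought.
- Ring order: arene ring C (bought) → rings A and B (one cyclisation) → ring B contracted → the two bridged rings ([5+2]).

Assumption: abietane/labdane numbering is used for 8, 9 and 16–25, fluorene numbering for 10–15 (C9 = ring carbon bearing CHO, C9a/C4a = ring-fusion sp2 carbons); α = face opposite the angular methyl.

**Step 1**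
Reactants: 1 1,2,4-trimethoxybenzene
Product: 3 1,2,4-trimethoxy-3-(propan-2-yl)benzene, via carbinol 2 (not isolated)
Conditions: n-BuLi, THF, 0 °C; acetone, −78 → 0 °C; then Et3SiH, TFA, CH2Cl2, 0 → 23 °C
Reagents that add atoms: acetone (CC(C)=O)
Why: Directed ortho-metalation at the C–H flanked by two OMe groups, 1,2-addition to acetone and ionic hydrogenation of the tertiary benzylic alcohol give the isopropyl arene as a single regioisomer.

**Step 2**
Reactants: 3 1,2,4-trimethoxy-3-(propan-2-yl)benzene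
Product: 4 1-(chloromethyl)-2,4,5-trimethoxy-3-(propan-2-yl)benzene
Conditions: (CH2O)n, HCl (g), 1,4-dioxane, 0 → 15 °C
Reagents that add atoms: formaldehyde from paraformaldehyde (C=O); hydrogen chloride (Cl)
Why: Blanc chloromethylation (SEAr) attacks C5, the only free position para to a methoxy group and ortho to another, as in 1,2,4-trimethoxybenzene itself.

**Step 3**
Reactants: 4 1-(chloromethyl)-2,4,5-trimethoxy-3-(propan-2-yl)benzene; 5 geranyl chloride
Product: 7 1-[(3E)-4,8-dimethylnona-3,7-dien-1-yl]-2,4,5-trimethoxy-3-(propan-2-yl)benzene, via benzylmagnesium chloride 6 (not isolated)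
Conditions: Mg, THF, 0 °C; then 5, Li2CuCl4 (3 mol%), −20 → 0 °C
Reagents that add atoms: none
Why: Kochi-type copper-catalysed Grignard coupling displaces the primary allylic chloride in SN2 fashion (the tertiary γ-terminus is not attacked), so the E-olefin of the geranyl unit is kept.

**Step 4**
Reactants: 7 1-[(3E)-4,8-dimethylnona-3,7-dien-1-yl]-2,4,5-trimethoxy-3-(propan-2-yl)benzene
Product: 8 (5S,10S)-11,12,14-trimethoxyabieta-8,11,13-triene
Conditions: (R)-3,3′-dichloro-BINOL·SbCl5 (1 equiv), CH2Cl2, −78 °C; recrystallise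
Reagents that add atoms: none
Why: Enantioselective proton-initiated polyene (cation–olefin) bicyclisation, established for methoxy-substituted homogeranyl arenes: enantiofacial protonation of the terminal olefin, chair–chair anti-addition across the E-alkene and Friedel–Crafts closure at the only free arene position set C5 (α-H) and C10 (β-CH3) trans; the (R)-ligand is taken as the one giving the natural (5S,10S) series, and the antipode is used if the sense is reversed for this arene.

**Step 5**
Reactants: 8 (5S,10S)-11,12,14-trimethoxyabieta-8,11,13-triene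
Product: 9 (5S,10S)-11,12,14-trimethoxyabieta-6,8,11,13-tetraene
Conditions: DDQ (1.05 equiv), 1,4-dioxane, 23 °C
Reagents that add atoms: none
Why: DDQ dehydrogenation by hydride abstraction from benzylic C7 (cation stabilised by the ortho and para methoxy groups) and loss of H6 gives the conjugated C6=C7 styrene without touching C5 or C10.

**Step 6**
Reactants: 9 (5S,10S)-11,12,14-trimethoxyabieta-6,8,11,13-tetraene
Product: 11 (4bS,8aS)-1,3,4-trimethoxy-4b,8,8-trimethyl-2-(propan-2-yl)-4b,5,6,7,8,8a-hexahydro-9H-fluorene-9-carbaldehyde, via dimethyl acetal 10 (not isolated)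
Conditions: PhI(OH)OTs (1.2 equiv), HC(OMe)3–MeOH, −10 → 0 °C; then 1 M HCl, THF, 23 °C
Reagents that add atoms: water (O)
Why: Iodine(III)-mediated oxidative ring contraction of a 1,2-dihydronaphthalene (semipinacol-type 1,2-aryl shift): iodination at C6 with methanol capture at benzylic C7, then migration of the electron-rich aryl carbon from C7 to C6 with loss of PhI makes ring B five-membered with the former C7 as an acetal (hydrolysed to CHO); the trans ring fusion is inherited from the decalin and the new C9 centre is an epimer mixture that step 7 erases.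

**Step 7**
Reactants: 11 (4bS,8aS)-1,3,4-trimethoxy-4b,8,8-trimethyl-2-(propan-2-yl)-4b,5,6,7,8,8a-hexahydro-9H-fluorene-9-carbaldehyde
Product: 15 (4bS,8aS,9R)-9-hydroxy-3-methoxy-4b,8,8-trimethyl-1,4-dioxo-2-(propan-2-yl)-4,4b,5,6,7,8,8a,9-octahydro-1H-fluorene-9-carbaldehyde, via quinone aldehyde 12 (not isolated), via quinone methide 13 (not isolated), via hydroquinone 14 (not isolated)
Conditions: CAN (2.3 equiv), MeCN–H2O (2:1), 0 °C, 15 min; then 1,4-benzoquinone (1.5 equiv), Ar, 30 °C
Reagents that add atoms: water (O)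
Why: Proposed new method: CAN oxidative demethylation (known) unmasks quinone 12, whose C9–H is α to the formyl group and vinylogously γ to the C4 carbonyl, so acid-catalysed enolisation gives the formyl quinone methide 13, water adds 1,6 to C9 from the open α-face (anti to the 4b- and 8β-methyl groups) to form the C9–O bond and the (9R) carbinol in hydroquinone 14, and benzoquinone re-oxidises 14 to quinone 15, which can no longer ionise at C9; the closest known reactions are the tautomerisation of alkylquinones to quinone methides with conjugate addition of water or alcohols and the benzylic oxidation of alkylhydroquinones.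

**Step 8**
Reactants: 16 (−)-abietic acid
Product: 18 13,14-dioxo-13,14-secoabiet-7-en-18-oic acid, via 13,14-diol 17 (not isolated)
Conditions: OsO4 (2 mol%), NaIO4 (4 equiv), 2,6-lutidine, dioxane–H2O (3:1), 23 °C
Reagents that add atoms: osmium tetroxide (O=[Os](=O)(=O)=O); sodium periodate ([Na+].[O-]I(=O)(=O)=O)
Why: Lemieux–Johnson cleavage (dihydroxylation then periodate glycol cleavage) takes the more accessible 13,14-olefin of the diene, after which the 7,8-olefin is part of an enal and deactivated; C4, C5, C9 and C10 come unchanged from abietic acid.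

**Step 9**
Reactants: 18 13,14-dioxo-13,14-secoabiet-7-en-18-oic acid
Product: 21 13-oxo-13,14-secoabiet-8(14)-en-18-oic acid, via tosylhydrazone 19 (not isolated), via allyl diazene 20 (not isolated)
Conditions: TsNHNH2 (1.05 equiv), THF, 23 °C; catecholborane (2.5 equiv), 0 °C; NaOAc·3H2O, 65 °C
Reagents that add atoms: none
Why: Kabalka reduction of an α,β-unsaturated tosylhydrazone (alkene-transposing Wolff–Kishner variant): the aldehyde condenses selectively over the hindered isopropyl ketone, C=N reduction and loss of sulfinate give the allyl diazene, and its retro-ene loss of N2 delivers H to C7 and moves the double bond to the exocyclic C8=CH2 position without involving C9.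

**Step 10**
Reactants: 21 13-oxo-13,14-secoabiet-8(14)-en-18-oic acid
Product: 22 12-hydroxy-13-oxo-13,14-secoabiet-8(14)-en-18-oic acid
Conditions: KHMDS (2.3 equiv), THF, −78 °C; 2-(phenylsulfonyl)-3-phenyloxaziridine (1.3 equiv); aq NH4Cl
Reagents that add atoms: 2-(phenylsulfonyl)-3-phenyloxaziridine (O=S(=O)(N1OC1c1ccccc1)c1ccccc1)
Why: Davis oxaziridine α-hydroxylation of the kinetic potassium enolate, formed at the CH2 (C12) and not at the isopropyl CH after the first equivalent of base has made the carboxylate; the C12 configuration is irrelevant because C12 becomes sp2.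

**Step 11**
Reactants: 22 12-hydroxy-13-oxo-13,14-secoabiet-8(14)-en-18-oic acid
Product: 23 12-oxo-13,14,15,16-tetranorlabd-8(17)-en-18-oic acid
Conditions: NaIO4 (1.5 equiv), THF–H2O (3:1), 23 °C
Reagents that add atoms: none
Why: Periodate (Malaprade-type) cleavage of the α-hydroxy ketone between C12 and C13 gives the C12 aldehyde and leaves the 1,1-disubstituted olefin alone.

**Step 12**
Reactants: 23 12-oxo-13,14,15,16-tetranorlabd-8(17)-en-18-oic acid
Product: 24 (12E)-14-oxo-15-norlabda-8(17),12-dien-18-oic acid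
Conditions: Ph3P=C(CH3)CHO (1.5 equiv), toluene, 90 °C
Reagents that add atoms: 2-(triphenylphosphoranylidene)propanal (CC(C=O)=P(c1ccccc1)(c1ccccc1)c1ccccc1)
Why: Wittig olefination with a stabilised α-branched ylide gives the trisubstituted enal with high E-selectivity, which fixes the C12=C13 geometry of the target.

**Step 13**
Reactants: 24 (12E)-14-oxo-15-norlabda-8(17),12-dien-18-oic acid
Product: 25 trans-ozic acid [(4R,5R,9S,10R)-labda-8(17),12E,14-trien-18-oic acid]
Conditions: Ph3PCH3Br (3.0 equiv), KOtBu (2.9 equiv), THF, 0 °C; aq citric acid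
Reagents that add atoms: methylenetriphenylphosphorane made from methyltriphenylphosphonium bromide (C=P(c1ccccc1)(c1ccccc1)c1ccccc1)
Why: Wittig methylenation of the enal carbonyl (1,2-addition only) completes the 12E,14-diene; one equivalent of ylide is consumed by the carboxylic acid.

**Step 14**
Reactants: 15 (4bS,8aS,9R)-9-hydroxy-3-methoxy-4b,8,8-trimethyl-1,4-dioxo-2-(propan-2-yl)-4,4b,5,6,7,8,8a,9-octahydro-1H-fluorene-9-carbaldehyde; 25 trans-ozic acid
Product: 26 target CNP0124601.1
Conditions: TiCl4–Ti(OiPr)4 (2:1, 3 equiv Ti), 2,6-di-tert-butyl-4-methylpyridine, CH2Cl2, −78 → −40 °C; aq NaHCO3, then pH 3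
Reagents that add atoms: none
Why: Lewis-acid-promoted [5+2] cycloaddition of a 2-alkoxy-1,4-benzoquinone with an alkene (perezone–pipitzol type): Ti(IV) chelated by the C4 carbonyl and 3-OMe makes C9a electrophilic, the terminal CH2 (C15) of the diene bonds to C9a from the α-face (anti to the 4b-methyl and the 9β-formyl group), the allyl cation held under the titanium enolate is closed at C14 by the enol-ether carbon C2 so that the dienyl residue sits endo toward the enol bridge, and chloride removes the O-methyl group to leave the diosphenol with C1 as the bridging ketone.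

**Compound list**
1 | 1,2,4-trimethoxybenzene | COc1ccc(OC)c(OC)c1 | starting material
2 | 2-(2,3,6-trimethoxyphenyl)propan-2-ol | COc1ccc(OC)c(C(C)(C)O)c1OC | intermediate
3 | 1,2,4-trimethoxy-3-(propan-2-yl)benzene | COc1ccc(OC)c(C(C)C)c1OC | intermediate
4 | 1-(chloromethyl)-2,4,5-trimethoxy-3-(propan-2-yl)benzene | ClCc1cc(OC)c(OC)c(C(C)C)c1OC | intermediate
5 | geranyl chloride, (2E)-1-chloro-3,7-dimethylocta-2,6-diene | CC(C)=CCC/C(C)=C/CCl | starting material
6 | [2,4,5-trimethoxy-3-(propan-2-yl)benzyl]magnesium chloride | Cl[Mg]Cc1cc(OC)c(OC)c(C(C)C)c1OC | intermediate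
7 | 1-[(3E)-4,8-dimethylnona-3,7-dien-1-yl]-2,4,5-trimethoxy-3-(propan-2-yl)benzene | CC(C)=CCC/C(C)=C/CCc1cc(OC)c(OC)c(C(C)C)c1OC | intermediate
8 | (5S,10S)-11,12,14-trimethoxyabieta-8,11,13-triene (5α-H, 10β-CH3) | COc1c(OC)c(C(C)C)c(OC)c2c1[C@@]1(C)CCCC(C)(C)[C@@H]1CC2 | intermediate
9 | (5S,10S)-11,12,14-trimethoxyabieta-6,8,11,13-tetraene | COc1c(OC)c(C(C)C)c(OC)c2c1[C@@]1(C)CCCC(C)(C)[C@@H]1C=C2 | intermediate
10 | (4bS,8aS)-9-(dimethoxymethyl)-1,3,4-trimethoxy-4b,8,8-trimethyl-2-(propan-2-yl)-4b,5,6,7,8,8a-hexahydro-9H-fluorene (C9 epimers) | COc1c(OC)c(C(C)C)c(OC)c2c1[C@@]1(C)CCCC(C)(C)[C@@H]1C2C(OC)OC | intermediate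
11 | (4bS,8aS)-1,3,4-trimethoxy-4b,8,8-trimethyl-2-(propan-2-yl)-4b,5,6,7,8,8a-hexahydro-9H-fluorene-9-carbaldehyde (C9 epimers; 8a-H α, 4b-CH3 β) | COc1c(OC)c(C(C)C)c(OC)c2c1[C@@]1(C)CCCC(C)(C)[C@@H]1C2C=O | intermediate
12 | (4bS,8aS)-3-methoxy-4b,8,8-trimethyl-1,4-dioxo-2-(propan-2-yl)-4,4b,5,6,7,8,8a,9-octahydro-1H-fluorene-9-carbaldehyde (C9 epimers) | COC1=C(C(C)C)C(=O)C2=C(C1=O)[C@@]1(C)CCCC(C)(C)[C@@H]1C2C=O | intermediate
13 | quinone methide tautomer, (4bS,8aS)-4-hydroxy-3-methoxy-4b,8,8-trimethyl-1-oxo-2-(propan-2-yl)-4b,5,6,7,8,8a-hexahydro-1H-fluorene-9-carbaldehyde (C9=C9a, C4a=C4, C2=C3) | COC1=C(C(C)C)C(=O)C=2C(=C1O)[C@@]1(C)CCCC(C)(C)[C@@H]1C2C=O | intermediate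
14 | (4bS,8aS,9R)-1,4,9-trihydroxy-3-methoxy-4b,8,8-trimethyl-2-(propan-2-yl)-4b,5,6,7,8,8a-hexahydro-9H-fluorene-9-carbaldehyde | COc1c(C(C)C)c(O)c2c(c1O)[C@@]1(C)CCCC(C)(C)[C@@H]1[C@]2(O)C=O | intermediate
15 | (4bS,8aS,9R)-9-hydroxy-3-methoxy-4b,8,8-trimethyl-1,4-dioxo-2-(propan-2-yl)-4,4b,5,6,7,8,8a,9-octahydro-1H-fluorene-9-carbaldehyde (9-OH α, 9-CHO β, trans ring fusion) | COC1=C(C(C)C)C(=O)C2=C(C1=O)[C@@]1(C)CCCC(C)(C)[C@@H]1[C@]2(O)C=O | intermediate
16 | (−)-abietic acid, abieta-7,13-dien-18-oic acid | CC(C)C1=CC2=CC[C@@H]3[C@@]([C@H]2CC1)(CCC[C@@]3(C)C(=O)O)C | starting material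
17 | 13,14-dihydroxyabiet-7-en-18-oic acid (cis-diol, C13/C14 configuration not relevant) | CC(C)C1(O)C(O)C2=CC[C@@H]3[C@@]([C@H]2CC1)(CCC[C@@]3(C)C(=O)O)C | intermediate
18 | 13,14-dioxo-13,14-secoabiet-7-en-18-oic acid (C14 enal on C8, isopropyl ketone at C13; 4α-CO2H, 5α-H, 9α-H, 10β-CH3) | O=CC1=CC[C@@H]2[C@@]([C@H]1CCC(=O)C(C)C)(CCC[C@@]2(C)C(=O)O)C | intermediate
19 | C14 p-toluenesulfonylhydrazone of 18 | Cc1ccc(cc1)S(=O)(=O)N/N=C/C1=CC[C@@H]2[C@@]([C@H]1CCC(=O)C(C)C)(CCC[C@@]2(C)C(=O)O)C | intermediate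
20 | 14-diazenyl-13-oxo-13,14-secoabiet-7-en-18-oic acid | N=NCC1=CC[C@@H]2[C@@]([C@H]1CCC(=O)C(C)C)(CCC[C@@]2(C)C(=O)O)C | intermediate
21 | 13-oxo-13,14-secoabiet-8(14)-en-18-oic acid (exocyclic C8=CH2) | C=C1CC[C@@H]2[C@@]([C@H]1CCC(=O)C(C)C)(CCC[C@@]2(C)C(=O)O)C | intermediate
22 | 12-hydroxy-13-oxo-13,14-secoabiet-8(14)-en-18-oic acid (C12 epimers) | C=C1CC[C@@H]2[C@@]([C@H]1CC(O)C(=O)C(C)C)(CCC[C@@]2(C)C(=O)O)C | intermediate
23 | 12-oxo-13,14,15,16-tetranorlabd-8(17)-en-18-oic acid | C=C1CC[C@@H]2[C@@]([C@H]1CC=O)(CCC[C@@]2(C)C(=O)O)C | intermediate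
24 | (12E)-14-oxo-15-norlabda-8(17),12-dien-18-oic acid | C=C1CC[C@@H]2[C@@]([C@H]1C/C=C(\C)C=O)(CCC[C@@]2(C)C(=O)O)C | intermediate
25 | trans-ozic acid, (4R,5R,9S,10R)-labda-8(17),12E,14-trien-18-oic acid | C=C1CC[C@@H]2[C@@]([C@H]1C/C=C(\C)C=C)(CCC[C@@]2(C)C(=O)O)C | intermediate
26 | CNP0124601.1, [5+2] adduct of 25 (C15→C9a, C14→C2 of 15) with 3-hydroxy-2,8-dioxobicyclo[3.2.1]oct-3-ene core | C=C1CC[C@@H]2[C@](C)(CCC[C@@]2(C)C(=O)O)[C@H]1C/C=C(\C)[C@@H]1C[C@@]23C(=O)[C@]1(C(C)C)C(=O)C(O)=C2[C@@]1(C)CCCC(C)(C)[C@@H]1[C@]3(O)C=O | target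

**Totals and risks**
Total step count: 14. Longest linear sequence: 8 steps (1 → 26 through steps 1–7 and 14); the abietic acid branch is 6 steps plus the coupling.

Step 7 (the proposed new step). The quinone methide may lose H8a to give the conjugated C8a=C9 enal instead of adding water, or the α-hydroxy aldehyde may be cleaved oxidatively. Fallback with known chemistry: set out from 11, make the potassium enolate of the aldehyde (KHMDS, THF, −78 °C) and oxidise it from the α-face with 2-(phenylsulfonyl)-3-phenyloxaziridine to the trimethoxy hydroxy aldehyde F1, then oxidise the arene with CAN (MeCN–H2O, 0 °C); this comes back to the route at 15.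

Step 14. The quinone is fully substituted and sits next to a quaternary carbinol; a carbonyl-ene reaction of the aldehyde with the exocyclic olefin, incomplete O-demethylation or the wrong face or endo/exo sense are all possible. Fallback: set out from 15, cleave the vinylogous methyl ester with LiCl in DMF (60 °C) to the free hydroxyquinone F6, and run the perezone-type cationic [5+2] of the 2-hydroxy-1,4-quinone with 25 under BF3·OEt2 (CH2Cl2, −40 °C) or in hexafluoroisopropanol, where no dealkylation is needed; this comes back at 26.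

Step 6. The iodine(III) reagent may oxidise the electron-rich arene or give 1,2-dimethoxylation instead of aryl migration. Fallback: set out from 8 and oxidise the benzylic position with DDQ in wet dioxane–AcOH to the 7-ketone F2. Acylate C6 (LiHMDS, then CF3CO2CH2CF3) to the trifluoroacetyl ketone F3, and transfer the diazo group (MsN3, Et3N) to give the diazo ketone F4. Photochemical Wolff rearrangement in MeOH (350 nm) contracts ring B by the same aryl shift to the methyl ester F5, and DIBAL-H at −78 °C reduces it to the aldehyde; this comes back at 11.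

**Further compounds**
F1 | step 7 | (4bS,8aS,9R)-9-hydroxy-1,3,4-trimethoxy-4b,8,8-trimethyl-2-(propan-2-yl)-4b,5,6,7,8,8a-hexahydro-9H-fluorene-9-carbaldehyde | COc1c(OC)c(C(C)C)c(OC)c2c1[C@@]1(C)CCCC(C)(C)[C@@H]1[C@]2(O)C=O
F2 | step 6 | (5S,10S)-11,12,14-trimethoxyabieta-8,11,13-trien-7-one | COc1c(OC)c(C(C)C)c(OC)c2c1[C@@]1(C)CCCC(C)(C)[C@@H]1CC2=O
F3 | step 6 | (5S,10S)-11,12,14-trimethoxy-6-(trifluoroacetyl)abieta-8,11,13-trien-7-one | COc1c(OC)c(C(C)C)c(OC)c2c1[C@@]1(C)CCCC(C)(C)[C@@H]1C(C(=O)C(F)(F)F)C2=O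
F4 | step 6 | (5S,10S)-6-diazo-11,12,14-trimethoxyabieta-8,11,13-trien-7-one | COc1c(OC)c(C(C)C)c(OC)c2c1[C@@]1(C)CCCC(C)(C)[C@@H]1C(=[N+]=[N-])C2=O
F5 | step 6 | methyl (4bS,8aS)-1,3,4-trimethoxy-4b,8,8-trimethyl-2-(propan-2-yl)-4b,5,6,7,8,8a-hexahydro-9H-fluorene-9-carboxylate | COc1c(OC)c(C(C)C)c(OC)c2c1[C@@]1(C)CCCC(C)(C)[C@@H]1C2C(=O)OC
F6 | step 14 | (4bS,8aS,9R)-3,9-dihydroxy-4b,8,8-trimethyl-1,4-dioxo-2-(propan-2-yl)-4,4b,5,6,7,8,8a,9-octahydro-1H-fluorene-9-carbaldehyde | OC1=C(C(C)C)C(=O)C2=C(C1=O)[C@@]1(C)CCCC(C)(C)[C@@H]1[C@]2(O)C=O
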